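**Assumption (one line):** CIP analysis of the target SMILES gives the flavanone C2 as (S). The target is 5′-prenylhesperetin, (2S)-5,7,3′-trihydroxy-4′-methoxy-5′-prenylflavanone. I take whichever antipode of the trans-diaminocyclohexane catalyst delivers (2S), to be identified by screening both enantiomers of the catalyst.

## Retrosynthetic overview
1. Disconnect C2–O1 (6-endo oxa-Michael). This gives an unprotected 2′,4′,6′-trihydroxychalcone. The pyranone ring is the only ring formed, in the last step, where a bifunctional organocatalyst sets C2.
2. Disconnect the chalcone C=C (Claisen–Schmidt) into phloroacetophenone and 3-hydroxy-4-methoxy-5-prenylbenzaldehyde.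
3. Disconnect the aryl–prenyl bond (Stille) to 3-bromo-5-hydroxy-4-methoxybenzaldehyde (5-bromoisovanillin).
4. Disconnect the methyl ether (regioselective 4-O-methylation) to 3-bromo-4,5-dihydroxybenzaldehyde. Both aromatic rings are therefore pre-existing commercial arenes.

## Route

**Step 1**
Reactants: 1 (3-bromo-4,5-dihydroxybenzaldehyde) + 2 (iodomethane)
Product: 3 (3-bromo-5-hydroxy-4-methoxybenzaldehyde)
Conditions: MeI (1.0 equiv), NaHCO3 (1.1 equiv), DMF, 40 °C, 16 h
Reagents that add atoms: iodomethane, CI
Why: The 4-OH is para to CHO and ortho to Br, so it is the most acidic OH. Weak base and one equivalent of MeI therefore give selective O4-methylation (Williamson ether synthesis, as in the 4-selective alkylation of protocatechualdehydes). No stereocentre is involved.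

**Step 2**
Reactants: 3 + 4 (tributyl(3-methylbut-2-en-1-yl)stannane)
Product: 5 (3-hydroxy-4-methoxy-5-(3-methylbut-2-en-1-yl)benzaldehyde)
Conditions: Pd(PPh3)4 (5 mol %), LiCl (3 equiv), DMF, 90 °C, 12 h
Reagents that add atoms: prenyltributylstannane, CCCC[Sn](CCCC)(CCCC)CC=C(C)C (supplies the prenyl group)
Why: Stille coupling. Transmetalation followed by reductive elimination at the less hindered primary allyl terminus of the π-allyl-Pd intermediate gives the linear prenyl arene rather than the reverse-prenyl one. The aldehyde and the free phenol are tolerated, because uncatalysed allylstannane addition to aldehydes needs Lewis-acid activation and is slow here relative to oxidative addition of the aryl bromide.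

**Step 3**
Reactants: 5 + 6 (2′,4′,6′-trihydroxyacetophenone)
Product: 7 ((E)-3-(3-hydroxy-4-methoxy-5-prenylphenyl)-1-(2,4,6-trihydroxyphenyl)prop-2-en-1-one)
Conditions: KOH (8 equiv), EtOH/H2O, 25 °C, 48 h, N2, dark; quench into cold 1 M HCl to pH 4, 0 °C, extract at once
Reagents that add atoms: none (6 is the numbered ketone partner; KOH and HCl leave no atoms in the product)
Why: Claisen–Schmidt aldol condensation. The 3-phenoxide sits meta to CHO and only mildly deactivates it, and the prenyl alkene is base-stable. The E-enone forms under thermodynamic control. The cold, mildly acidic quench limits racemic background cyclization.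

**Step 4**
Reactants: 7
Product: 8 ((2S)-5,7,3′-trihydroxy-4′-methoxy-5′-prenylflavanone, the target)
Conditions: 9 (10 mol %, enantiomer chosen for the configuration of 8), MTBE, 0 °C, 72 h, then direct silica chromatography
Reagents that add atoms: none (9 is a catalyst and is not incorporated)
Why: Proposed new method: an enantioselective 6-endo-trig oxa-Michael cyclization of a fully unprotected, prenylated 2′,4′,6′-trihydroxychalcone, catalysed by a trans-cyclohexanediamine squaramide–tertiary-amine (chalcone-isomerase-mimetic design). The protonated amine acts as a general base/acid shuttle toward the 2′-OH. The squaramide N–H groups clamp the acidic 4′-phenol/phenolate and the carbonyl, locking the s-cis enone and exposing one β-face, which sets C2 as (S). The 5-OH···O=C4 chelate stabilizes the product and slows retro-Michael racemization. The closest known reaction types are cinchona/Takemoto-thiourea-catalysed oxa-Michael cyclization of protected 2′-hydroxychalcones and enzymatic chalcone isomerase.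

## Compound list
1 | 3-bromo-4,5-dihydroxybenzaldehyde | O=Cc1cc(O)c(O)c(Br)c1 | starting material
2 | iodomethane | CI | starting material
3 | 3-bromo-5-hydroxy-4-methoxybenzaldehyde | COc1c(O)cc(C=O)cc1Br | intermediate
4 | tributyl(3-methylbut-2-en-1-yl)stannane | CCCC[Sn](CCCC)(CCCC)CC=C(C)C | starting material
5 | 3-hydroxy-4-methoxy-5-prenylbenzaldehyde | COc1c(O)cc(C=O)cc1CC=C(C)C | intermediate
6 | 2′,4′,6′-trihydroxyacetophenone | CC(=O)c1c(O)cc(O)cc1O | starting material
7 | (E)-2′,4′,6′,3-tetrahydroxy-4-methoxy-5-prenylchalcone | COc1c(O)cc(/C=C/C(=O)c2c(O)cc(O)cc2O)cc1CC=C(C)C | intermediate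
8 | (2S)-5,7,3′-trihydroxy-4′-methoxy-5′-prenylflavanone | COc1c(O)cc([C@@H]2CC(=O)c3c(O)cc(O)cc3O2)cc1CC=C(C)C | target
9 | 3-{[trans-2-(dimethylamino)cyclohexyl]amino}-4-{[3,5-bis(trifluoromethyl)phenyl]amino}cyclobut-3-ene-1,2-dione (squaramide organocatalyst; the structure does not show its hand) | CN(C)C1CCCCC1NC1=C(Nc2cc(C(F)(F)F)cc(C(F)(F)F)c2)C(=O)C1=O | starting material (catalyst, not incorporated into the product)

**Total step count:** 4
**Longest linear sequence:** 4 (1 → 3 → 5 → 7 → 8)

## Three steps most likely to fail
1. **Step 4 (proposed new step).** Background racemic cyclization, retro-oxa-Michael racemization, or catalyst quenching by the acidic 4′-OH could give low ee.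
 Fallback (known chemistry): cyclize 7 racemically (NaOAc, MeOH, reflux), resolve the enantiomers by preparative chiral-phase HPLC/SFC, and racemize and recycle the (R)-isomer with mild base.
2. **Step 3.** Claisen–Schmidt condensation on polyphenolic partners with no protecting groups may give low yield because of polyanion formation.
 Fallback: use the 2′-OH-4′,6′-bis(OMOM)acetophenone and the 3-OMOM aldehyde, condense under KOH/EtOH, then remove the MOM groups with HCl/MeOH before or after cyclization.
3. **Step 2.** Stille prenylation may give branched (reverse-prenyl) product, protodebromination, or allylation of the aldehyde.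
 Fallback: Stille coupling of 3 with allyltributylstannane, then cross-metathesis with 2-methyl-2-butene (Grubbs II) to form the prenyl group.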